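**Plan**

- Labdane numbering is used: ring A = C1–C5 and C10, ring B = C5–C10, C19 = carboxyl carbon on C4, C20 = methyl on C10, C17 = exocyclic methylene carbon, side chain C11–C16 on C9.
- Retrosynthesis cuts, in this order: the C15–O ester; C14–C15 and C13–C16 (alkyne carboalumination); C9–C11 together with C8=C17 (back to a C9 ketone); the ring-A bond C3–C4, with C1–O rejoined as a lactone; then C10–C1 (aldol) and C4–C5 (Michael), which leaves 2-methylcyclohex-2-enone, a propanoate ketene acetal and acrolein.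
- Forward: ring B is bought as 2-methylcyclohexenone; Michael addition, aldol addition and lactonisation hang a temporary δ-lactone ring on it; ring A is closed by ring contraction of that lactone; the C1=C2 alkene left behind is hydrogenated; methylene, side chain and palmitate are then built from the C9 ketone.
- Enabling feature: C1 and C4 are 1,4-related across ring A and C4 carries the axial carboxyl C19, so a six-membered lactone ring made of C19, its oxygen, C1, C10, C5 and C4 holds a vinyl group (C2=C3) on C1 directly below C4.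
- Stereochemistry: C5 from the enantioselective Michael addition; C10 and C1 from the chair aldol, trans to the C5 substituent; C4 by chirality transfer from C1 in the ring contraction (both C4 epimers of the lactone converge); C9 by hydride delivery anti to C20; 13E from syn-carboalumination.

Key step: step 3

Assumption: the (S)-configured oxazaborolidinium ion is taken to add the ketene acetal to the face of 1 that gives (S)-3, by extrapolation from cyclohex-2-enone; if the sense is opposite, the (R)-catalyst is used and nothing else changes.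

**Step 1**
Reactants: 1 2-methylcyclohex-2-en-1-one; 2 (E)-1-methoxy-1-(trimethylsilyloxy)prop-1-ene
Product: 3 methyl (2RS)-2-[(1S)-2-methyl-3-(trimethylsilyloxy)cyclohex-2-en-1-yl]propanoate
Conditions: (S)-1-(2-methylphenyl)-3,3-diphenyltetrahydro-1H,3H-pyrrolo[1,2-c][1,3,2]oxazaborole (20 mol%), Tf2NH (20 mol%), Ph3PO (25 mol%), toluene, −20 °C
Reagents that add atoms: none
Why: Catalytic enantioselective Mukaiyama–Michael addition, in which the chiral oxazaborolidinium ion binds the enone carbonyl and shields one face of C5, and silyl transfer to the enolate oxygen fixes the tetrasubstituted enol ether needed in step 2; the C4 configuration is left open because step 3 erases it.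

**Step 2**
Reactants: 3 methyl (2RS)-2-[(1S)-2-methyl-3-(trimethylsilyloxy)cyclohex-2-en-1-yl]propanoate
Product: 6 (1R,4RS,4aS,8aR)-1-ethenyl-4,8a-dimethyloctahydro-1H-isochromene-3,8-dione, via dibutylboron enolate 4 (not isolated), via hydroxy ester 5 (not isolated)
Conditions: Bu2BOTf, CH2Cl2, 0 °C; acrolein, −78 °C to −20 °C; MeOH, pH 7 phosphate buffer; then PPTS, toluene, 80 °C
Reagents that add atoms: acrolein C=CC=O
Why: Silicon-to-boron exchange gives the boron enolate, whose aldol addition to acrolein through a closed six-membered chair transition state forms C10–C1 on the face opposite the C5 substituent and places the C1 oxygen anti to C5, so that acid-catalysed lactonisation onto the C19 ester should give the trans-fused δ-lactone with the vinyl group axial.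

**Step 3**
Reactants: 6 (1R,4RS,4aS,8aR)-1-ethenyl-4,8a-dimethyloctahydro-1H-isochromene-3,8-dione
Product: 9 (1S,4aS,8aR)-1,4a-dimethyl-5-oxo-1,2,4a,5,6,7,8,8a-octahydronaphthalene-1-carboxylic acid, via bis-silyl ketene acetal 7 (not isolated), via trimethylsilyl ester 8 (not isolated)
Conditions: LDA (2.4 equiv), TMSCl, Et3N, THF, −78 °C to rt; toluene, 110 °C; then 1 M HCl, THF
Reagents that add atoms: none
Why: LDA and TMSCl convert the lactone into its cyclic O-silyl ketene acetal (C4=C19, the same planar unit from either C4 epimer, with the C9 ketone masked in passing as its silyl enol ether), and on heating the array C4=C19–O–C1–C2=C3 undergoes a [3,3]-sigmatropic shift that forms C3–C4 and breaks C1–O. The closest known reaction type is the Ireland–Claisen ring contraction of ω-vinyl lactone silyl ketene acetals to cycloalkene carboxylic acids. Ring A (C1–C5 and C10) is closed as a cyclohexene by this suprafacial ring contraction through the boat-shaped six-atom transition state, the only one the lactone ring allows. The new quaternary stereocentre C4 is controlled by the C1 stereocentre and the trans ring fusion: the axial vinyl group can reach C4 only from the α-face, and C19, which was tied to the C1 oxygen on the other side, should end up axial and syn to the C10 methyl. The step needs enolisation of the lactone at C4 and bonding at C3 rather than C1; the first is secured because C4 is the only α-carbon of the lactone, the second because bonding from C1 would give a four-membered ring. Acid work-up frees the carboxylic acid and the C9 ketone.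

**Step 4**
Reactants: 9 (1S,4aS,8aR)-1,4a-dimethyl-5-oxo-1,2,4a,5,6,7,8,8a-octahydronaphthalene-1-carboxylic acid
Product: 10 (1S,4aS,8aR)-1,4a-dimethyl-5-oxodecahydronaphthalene-1-carboxylic acid
Conditions: H2 (1 atm), Pd/C, EtOAc, rt
Reagents that add atoms: none
Why: Heterogeneous hydrogenation of the only C=C bond, the disubstituted C1=C2 alkene left by the key step; no stereocentre is formed.

**Step 5**
Reactants: 10 (1S,4aS,8aR)-1,4a-dimethyl-5-oxodecahydronaphthalene-1-carboxylic acid
Product: 11 prop-2-en-1-yl (1S,4aS,8aR)-1,4a-dimethyl-5-oxodecahydronaphthalene-1-carboxylate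
Conditions: allyl bromide, K2CO3, DMF, rt
Reagents that add atoms: allyl bromide C=CCBr
Why: SN2 O-alkylation of the hindered carboxylate, which masks the acid for the organolithium step and is removed at no extra cost in step 9.

**Step 6**
Reactants: 11 prop-2-en-1-yl (1S,4aS,8aR)-1,4a-dimethyl-5-oxodecahydronaphthalene-1-carboxylate
Product: 12 prop-2-en-1-yl (1S,4aS,8aR)-1,4a-dimethyl-6-methylidene-5-oxodecahydronaphthalene-1-carboxylate
Conditions: paraformaldehyde, N-methylanilinium trifluoroacetate, THF, reflux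
Reagents that add atoms: paraformaldehyde (as formaldehyde) C=O
Why: Mannich-type α-methylenation (iminium addition to the enol, then amine elimination), regioselective because C8 is the only enolisable position next to the C9 ketone (C10 is quaternary).

**Step 7**
Reactants: 13 4-(trimethylsilyl)but-3-yn-1-ol
Product: 14 (4-iodobut-1-yn-1-yl)trimethylsilane
Conditions: I2, PPh3, imidazole, CH2Cl2, 0 °C to rt
Reagents that add atoms: iodine II
Why: Appel-type iodination, SN2 displacement of the alkoxyphosphonium ion by iodide at a primary carbon.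

**Step 8**
Reactants: 14 (4-iodobut-1-yn-1-yl)trimethylsilane; 12 prop-2-en-1-yl (1S,4aS,8aR)-1,4a-dimethyl-6-methylidene-5-oxodecahydronaphthalene-1-carboxylate
Product: 16 prop-2-en-1-yl (1S,4aS,5S,8aR)-5-[(methoxycarbonyl)oxy]-1,4a-dimethyl-6-methylidene-5-[4-(trimethylsilyl)but-3-yn-1-yl]decahydronaphthalene-1-carboxylate, via lithium alkoxide 15 (not isolated)
Conditions: 14, t-BuLi (2 equiv), Et2O, −78 °C; 12, −78 °C; ClCO2Me, −78 °C to rt
Reagents that add atoms: methyl chloroformate COC(=O)Cl
Why: Iodine–lithium exchange gives the primary alkyllithium, which should add 1,2 to the non-enolisable enone carbonyl from the α-face opposite the axial C20 methyl; the tertiary lithium alkoxide is trapped as its methyl carbonate, and the C9 configuration formed here is erased in step 9.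

**Step 9**
Reactants: 16 prop-2-en-1-yl (1S,4aS,5S,8aR)-5-[(methoxycarbonyl)oxy]-1,4a-dimethyl-6-methylidene-5-[4-(trimethylsilyl)but-3-yn-1-yl]decahydronaphthalene-1-carboxylate
Product: 17 (1S,4aR,5S,8aR)-1,4a-dimethyl-6-methylidene-5-[4-(trimethylsilyl)but-3-yn-1-yl]decahydronaphthalene-1-carboxylic acid
Conditions: Pd(OAc)2 (5 mol%), PBu3 (10 mol%), HCO2H, Et3N, THF, 40 °C
Reagents that add atoms: none
Why: Palladium-catalysed formate hydrogenolysis of the tertiary allylic carbonate (Tsuji–Trost ionisation by zerovalent palladium, then hydride transfer from the palladium formate to the more substituted allyl terminus C9), which should keep C8=C17 exocyclic and deliver hydrogen to the less hindered α-face of C9 so that the side chain is equatorial; the same catalyst and formate cleave the allyl ester.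

**Step 10**
Reactants: 17 (1S,4aR,5S,8aR)-1,4a-dimethyl-6-methylidene-5-[4-(trimethylsilyl)but-3-yn-1-yl]decahydronaphthalene-1-carboxylic acid
Product: 18 (1S,4aR,5S,8aR)-5-(but-3-yn-1-yl)-1,4a-dimethyl-6-methylidenedecahydronaphthalene-1-carboxylic acid
Conditions: K2CO3, MeOH, rt; then dilute HCl
Reagents that add atoms: none
Why: Base-mediated methanolysis of the alkynyl C–Si bond (protodesilylation); the alkenes and the acid are untouched.

**Step 11**
Reactants: 18 (1S,4aR,5S,8aR)-5-(but-3-yn-1-yl)-1,4a-dimethyl-6-methylidenedecahydronaphthalene-1-carboxylic acid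
Product: 20 (1S,4aR,5S,8aR)-5-[(3E)-5-hydroxy-3-methylpent-3-en-1-yl]-1,4a-dimethyl-6-methylidenedecahydronaphthalene-1-carboxylic acid, via alkenylalane 19 (not isolated)
Conditions: Me3Al (4 equiv), Cp2ZrCl2 (0.25 equiv), CH2Cl2, 0 °C to rt; paraformaldehyde, THF, rt; 1 M HCl
Reagents that add atoms: trimethylaluminium C[Al](C)C; paraformaldehyde (as formaldehyde) C=O
Why: Zirconium-catalysed syn-carboalumination of the terminal alkyne puts methyl on C13 and aluminium on C14, and the alkenylalane is hydroxymethylated by formaldehyde with retention, which sets the 13E geometry; the acid travels as its aluminium carboxylate and the 1,1-disubstituted C8=C17 alkene is inert.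

**Step 12**
Reactants: 20 (1S,4aR,5S,8aR)-5-[(3E)-5-hydroxy-3-methylpent-3-en-1-yl]-1,4a-dimethyl-6-methylidenedecahydronaphthalene-1-carboxylic acid
Product: 22 (1S,4aR,5S,8aR)-5-[(3E)-5-(hexadecanoyloxy)-3-methylpent-3-en-1-yl]-1,4a-dimethyl-6-methylidenedecahydronaphthalene-1-carboxylic acid, via mixed anhydride 21 (not isolated)
Conditions: palmitoyl chloride (2.5 equiv), pyridine, DMAP (cat.), CH2Cl2, 0 °C to rt; then H2O, THF, NaHCO3, rt; dilute HCl
Reagents that add atoms: palmitoyl chloride CCCCCCCCCCCCCCCC(=O)Cl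
Why: DMAP-catalysed acylation of the primary allylic alcohol by the acid chloride; the hindered C19 acid is acylated to a mixed anhydride, which water should cleave at its unhindered palmitoyl carbonyl during the aqueous stage.

**Compound list**

1 | 2-methylcyclohex-2-en-1-one | CC1=CCCCC1=O | starting material
2 | (E)-1-methoxy-1-(trimethylsilyloxy)prop-1-ene | C/C=C(\OC)O[Si](C)(C)C | starting material
3 | methyl (2RS)-2-[(1S)-2-methyl-3-(trimethylsilyloxy)cyclohex-2-en-1-yl]propanoate | C1CC[C@@H](C(C)C(=O)OC)C(C)=C1O[Si](C)(C)C | intermediate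
4 | methyl (2RS)-2-[(1S)-3-(dibutylboranyloxy)-2-methylcyclohex-2-en-1-yl]propanoate (dibutylboron enolate) | C1CC[C@@H](C(C)C(=O)OC)C(C)=C1OB(CCCC)CCCC | intermediate
5 | methyl (2RS)-2-[(1S,2R)-2-[(1R)-1-hydroxyprop-2-en-1-yl]-2-methyl-3-oxocyclohexyl]propanoate (hydroxy ester) | C1CC[C@@H](C(C)C(=O)OC)[C@](C)([C@H](O)C=C)C1=O | intermediate
6 | (1R,4RS,4aS,8aR)-1-ethenyl-4,8a-dimethyloctahydro-1H-isochromene-3,8-dione (trans-fused keto δ-lactone, vinyl axial) | C1CC[C@@H]2[C@](C)([C@@H](C=C)OC(=O)C2C)C1=O | intermediate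
7 | (1R,4aS,8aR)-1-ethenyl-4,8a-dimethyl-3,8-bis(trimethylsilyloxy)-4a,5,6,8a-tetrahydro-1H-isochromene (bis-silyl ketene acetal) | C=1CC[C@@H]2[C@](C)([C@@H](C=C)OC(O[Si](C)(C)C)=C2C)C1O[Si](C)(C)C | intermediate
8 | trimethylsilyl (1S,4aS,8aR)-1,4a-dimethyl-5-(trimethylsilyloxy)-1,2,4a,7,8,8a-hexahydronaphthalene-1-carboxylate | C=1CC[C@@H]2[C@](C)(C=CC[C@]2(C)C(=O)O[Si](C)(C)C)C1O[Si](C)(C)C | intermediate
9 | (1S,4aS,8aR)-1,4a-dimethyl-5-oxo-1,2,4a,5,6,7,8,8a-octahydronaphthalene-1-carboxylic acid | C1CC[C@@H]2[C@](C)(C=CC[C@]2(C)C(=O)O)C1=O | intermediate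
10 | (1S,4aS,8aR)-1,4a-dimethyl-5-oxodecahydronaphthalene-1-carboxylic acid | C1CC[C@@H]2[C@](C)(CCC[C@]2(C)C(=O)O)C1=O | intermediate
11 | prop-2-en-1-yl (1S,4aS,8aR)-1,4a-dimethyl-5-oxodecahydronaphthalene-1-carboxylate | C1CC[C@@H]2[C@](C)(CCC[C@]2(C)C(=O)OCC=C)C1=O | intermediate
12 | prop-2-en-1-yl (1S,4aS,8aR)-1,4a-dimethyl-6-methylidene-5-oxodecahydronaphthalene-1-carboxylate | C=C1CC[C@@H]2[C@](C)(CCC[C@]2(C)C(=O)OCC=C)C1=O | intermediate
13 | 4-(trimethylsilyl)but-3-yn-1-ol | OCCC#C[Si](C)(C)C | starting material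
14 | (4-iodobut-1-yn-1-yl)trimethylsilane | ICCC#C[Si](C)(C)C | intermediate
15 | prop-2-en-1-yl (1S,4aS,5S,8aR)-5-(lithiooxy)-1,4a-dimethyl-6-methylidene-5-[4-(trimethylsilyl)but-3-yn-1-yl]decahydronaphthalene-1-carboxylate (lithium alkoxide) | C=C1CC[C@@H]2[C@](C)(CCC[C@]2(C)C(=O)OCC=C)[C@@]1(CCC#C[Si](C)(C)C)O[Li] | intermediate
16 | prop-2-en-1-yl (1S,4aS,5S,8aR)-5-[(methoxycarbonyl)oxy]-1,4a-dimethyl-6-methylidene-5-[4-(trimethylsilyl)but-3-yn-1-yl]decahydronaphthalene-1-carboxylate | C=C1CC[C@@H]2[C@](C)(CCC[C@]2(C)C(=O)OCC=C)[C@@]1(CCC#C[Si](C)(C)C)OC(=O)OC | intermediate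
17 | (1S,4aR,5S,8aR)-1,4a-dimethyl-6-methylidene-5-[4-(trimethylsilyl)but-3-yn-1-yl]decahydronaphthalene-1-carboxylic acid | C=C1CC[C@@H]2[C@](C)(CCC[C@]2(C)C(=O)O)[C@H]1CCC#C[Si](C)(C)C | intermediate
18 | (1S,4aR,5S,8aR)-5-(but-3-yn-1-yl)-1,4a-dimethyl-6-methylidenedecahydronaphthalene-1-carboxylic acid | C=C1CC[C@@H]2[C@](C)(CCC[C@]2(C)C(=O)O)[C@H]1CCC#C | intermediate
19 | dimethylaluminium (1S,4aR,5S,8aR)-5-[(3E)-4-(dimethylalumanyl)-3-methylbut-3-en-1-yl]-1,4a-dimethyl-6-methylidenedecahydronaphthalene-1-carboxylate (alkenylalane) | C=C1CC[C@@H]2[C@](C)(CCC[C@]2(C)C(=O)O[Al](C)C)[C@H]1CC/C(C)=C/[Al](C)C | intermediate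
20 | (1S,4aR,5S,8aR)-5-[(3E)-5-hydroxy-3-methylpent-3-en-1-yl]-1,4a-dimethyl-6-methylidenedecahydronaphthalene-1-carboxylic acid (isocupressic acid) | C=C1CC[C@@H]2[C@](C)(CCC[C@]2(C)C(=O)O)[C@H]1CC/C(C)=C/CO | intermediate
21 | mixed anhydride of hexadecanoic acid with the C19 acid of 22 | C=C1CC[C@@H]2[C@](C)(CCC[C@]2(C)C(=O)OC(=O)CCCCCCCCCCCCCCC)[C@H]1CC/C(C)=C/COC(=O)CCCCCCCCCCCCCCC | intermediate
22 | (1S,4aR,5S,8aR)-5-[(3E)-5-(hexadecanoyloxy)-3-methylpent-3-en-1-yl]-1,4a-dimethyl-6-methylidenedecahydronaphthalene-1-carboxylic acid | C=C1CC[C@@H]2[C@](C)(CCC[C@]2(C)C(=O)O)[C@H]1CC/C(C)=C/COC(=O)CCCCCCCCCCCCCCC | target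

**Totals**

Total step count: 12. Longest linear sequence: 11 (steps 1–6 and 8–12; step 7 is a one-step branch).

**Steps most likely to fail**

Step 1. The α-methyl group of 1 slows Lewis-acid activation, so a racemic silyl-cation-catalysed background addition could compete and facial selectivity at C5 would be lost. The fallback sets out from 2. The same catalyst is applied to cyclohex-2-en-1-one, the substrate class for which this addition is established, and should give methyl (2RS)-2-[(1R)-3-(trimethylsilyloxy)cyclohex-2-en-1-yl]propanoate F1. Regiospecific methylation of its enolate (MeI, benzyltrimethylammonium fluoride, THF, −78 °C to 0 °C) should give methyl (2RS)-2-[(1R)-2-methyl-3-oxocyclohexyl]propanoate F2. Silylation under equilibrating conditions (TMSCl, NaI, Et3N, MeCN) forms the more substituted enol ether and comes back to the route at 3.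

Step 2. Silicon-to-boron exchange may be incomplete at the hindered tetrasubstituted enol ether, or an open silyl-triflate-promoted aldol pathway may compete; either would erode control at C1, and a lactone with an equatorial vinyl group cannot rearrange in step 3. The fallback sets out from 3. Mukaiyama-type alkylation with trimethyl orthoformate (TMSOTf cat., CH2Cl2, −78 °C), again trans to the C5 substituent, should give methyl (2RS)-2-[(1S,2R)-2-(dimethoxymethyl)-2-methyl-3-oxocyclohexyl]propanoate F3. Aqueous CF3CO2H frees methyl (2RS)-2-[(1S,2R)-2-formyl-2-methyl-3-oxocyclohexyl]propanoate F4. Vinylmagnesium bromide (THF, −78 °C) adds to the aldehyde within a magnesium chelate to the C9 ketone oxygen, from the side of the C10 methyl, which should give the same hydroxy ester 5. Lactonisation as in step 2 comes back to the route at 6.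

Step 9. Hydride may be transferred to the wrong allyl terminus (endocyclic alkene), β-hydride elimination may give a diene, facial control at C9 may be lost, or the palladium hydride may partly reduce the silylalkyne. The fallback sets out from 11 and replaces steps 6, 8 and 9 by the classical 8-ketone route. KHMDS and PhNTf2 should give prop-2-en-1-yl (1S,4aS,8aR)-1,4a-dimethyl-5-{[(trifluoromethyl)sulfonyl]oxy}-1,2,3,4,4a,7,8,8a-octahydronaphthalene-1-carboxylate F5. Zinc dust converts 14 into iodo[4-(trimethylsilyl)but-3-yn-1-yl]zinc F6, and Negishi coupling under PdCl2(dppf) should give prop-2-en-1-yl (1S,4aS,8aR)-1,4a-dimethyl-5-[4-(trimethylsilyl)but-3-yn-1-yl]-1,2,3,4,4a,7,8,8a-octahydronaphthalene-1-carboxylate F7. m-CPBA epoxidises the ring alkene from the α-face to the 8α,9α-epoxide of F7 F8. BF3·OEt2 opens it at C9 with 1,2-hydride shift (Meinwald rearrangement) to prop-2-en-1-yl (1S,4aS,5R,8aR)-1,4a-dimethyl-6-oxo-5-[4-(trimethylsilyl)but-3-yn-1-yl]decahydronaphthalene-1-carboxylate F9, whose C9 centre is equilibrated with DBU to the equatorial side chain. Wittig methylenation (Ph3P=CH2) should give prop-2-en-1-yl (1S,4aR,5S,8aR)-1,4a-dimethyl-6-methylidene-5-[4-(trimethylsilyl)but-3-yn-1-yl]decahydronaphthalene-1-carboxylate F10. Pd(PPh3)4 and morpholine remove the allyl group and come back to the route at 17.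

**Further compounds**

F1 | step 1 | methyl (2RS)-2-[(1R)-3-(trimethylsilyloxy)cyclohex-2-en-1-yl]propanoate | C1CC[C@@H](C(C)C(=O)OC)C=C1O[Si](C)(C)C
F2 | step 1 | methyl (2RS)-2-[(1R)-2-methyl-3-oxocyclohexyl]propanoate (epimers at the methyl-bearing ring carbon) | C1CC[C@@H](C(C)C(=O)OC)C(C)C1=O
F3 | step 2 | methyl (2RS)-2-[(1S,2R)-2-(dimethoxymethyl)-2-methyl-3-oxocyclohexyl]propanoate | C1CC[C@@H](C(C)C(=O)OC)[C@](C)(C(OC)OC)C1=O
F4 | step 2 | methyl (2RS)-2-[(1S,2R)-2-formyl-2-methyl-3-oxocyclohexyl]propanoate | C1CC[C@@H](C(C)C(=O)OC)[C@](C)(C=O)C1=O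
F5 | step 9 | prop-2-en-1-yl (1S,4aS,8aR)-1,4a-dimethyl-5-{[(trifluoromethyl)sulfonyl]oxy}-1,2,3,4,4a,7,8,8a-octahydronaphthalene-1-carboxylate | C=1CC[C@@H]2[C@](C)(CCC[C@]2(C)C(=O)OCC=C)C1OS(=O)(=O)C(F)(F)F
F6 | step 9 | iodo[4-(trimethylsilyl)but-3-yn-1-yl]zinc | I[Zn]CCC#C[Si](C)(C)C
F7 | step 9 | prop-2-en-1-yl (1S,4aS,8aR)-1,4a-dimethyl-5-[4-(trimethylsilyl)but-3-yn-1-yl]-1,2,3,4,4a,7,8,8a-octahydronaphthalene-1-carboxylate | C=1CC[C@@H]2[C@](C)(CCC[C@]2(C)C(=O)OCC=C)C1CCC#C[Si](C)(C)C
F8 | step 9 | 8α,9α-epoxide of F7 (labdane numbering) | [C@@H]13CC[C@@H]2[C@](C)(CCC[C@]2(C)C(=O)OCC=C)[C@]1(CCC#C[Si](C)(C)C)O3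
F9 | step 9 | prop-2-en-1-yl (1S,4aS,5R,8aR)-1,4a-dimethyl-6-oxo-5-[4-(trimethylsilyl)but-3-yn-1-yl]decahydronaphthalene-1-carboxylate | O=C1CC[C@@H]2[C@](C)(CCC[C@]2(C)C(=O)OCC=C)[C@H]1CCC#C[Si](C)(C)C
F10 | step 9 | prop-2-en-1-yl (1S,4aR,5S,8aR)-1,4a-dimethyl-6-methylidene-5-[4-(trimethylsilyl)but-3-yn-1-yl]decahydronaphthalene-1-carboxylate | C=C1CC[C@@H]2[C@](C)(CCC[C@]2(C)C(=O)OCC=C)[C@H]1CCC#C[Si](C)(C)C
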